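1. Numbering: ring C1(CH2OAc)=C2H–C3(=O)–C4–C5H–C6(=O) with the oxirane on C4–C5; side chain C1'(OAc)–C2'=C3'(Me)–C4'=C5'–C6'HO on C4.
2. Retrosynthetic cuts: C3=O and C6=O back to silyl-protected carbinols; C4'=C5' (Wittig); ring bond C1=C2 (ring-closing metathesis); C2–C3 and C1–C6 (two alkenylchromium additions to aldehydes); the oxirane oxygen; C4–C1' (vinylalane aldol).
3. Forward: a C4 ynoate (C3–C6) and a C5 enal (C1'–C4') are joined, the resulting Z-alkene C4=C5 is epoxidised, both CH2O arms become alkenyl carbinols, and the only carbocycle is closed last across C1=C2; the chain is then lengthened and C3/C6 are oxidised.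
4. Enabling feature: C1=C2 is the only ring alkene and lies opposite the C4–C5 oxirane, whose cis fusion holds the C3 and C6 arms on one face; C3 and C6 end as ketones, so their carbinol configuration is free.
5. Stereochemistry: C4 and C5 come from a kinetic-resolution epoxidation of the racemic C1' carbinol with Ti(Oi-Pr)4, D-(−)-diisopropyl tartrate and t-BuOOH. That reaction gives the erythro epoxy alcohol, whereas the target is threo along C2'–C1'–C4–C5, so C1' is inverted in the step that introduces its acetate (Mitsunobu).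

Key step: step 20

Abbreviations: TBS = tert-butyldimethylsilyl, PMB = 4-methoxybenzyl, DIPT = diisopropyl tartrate, DMP = Dess–Martin periodinane, NMO = N-methylmorpholine N-oxide.

**Route**

Step 1
Reactants: 1 1,1-dimethoxyacetone
Product: 2 ethyl (2E)-4,4-dimethoxy-3-methylbut-2-enoate
Conditions: (EtO)2P(O)CH2CO2Et, NaH, THF, 0 °C to rt
Reagents that add atoms: triethyl phosphonoacetate, CCOC(=O)CP(=O)(OCC)OCC
Why: Horner–Wadsworth–Emmons olefination of the methyl ketone should place the ester trans to the larger acetal-bearing carbon (E), the minor Z isomer being removed by chromatography.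

Step 2
Reactants: 2 ethyl (2E)-4,4-dimethoxy-3-methylbut-2-enoate
Product: 3 (2E)-4,4-dimethoxy-3-methylbut-2-en-1-ol
Conditions: i-Bu2AlH, CH2Cl2, −78 °C
Reagents that add atoms: none
Why: 1,2-reduction of the enoate with i-Bu2AlH at low temperature stops at the allylic alcohol and leaves the dimethyl acetal and the alkene geometry untouched.

Step 3
Reactants: 3 (2E)-4,4-dimethoxy-3-methylbut-2-en-1-ol
Product: 4 (2E)-4,4-dimethoxy-3-methylbut-2-enal
Conditions: activated MnO2, CH2Cl2, rt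
Reagents that add atoms: none
Why: allylic oxidation with MnO2 is selective for the allylic alcohol and is neutral, so neither the acetal nor the E geometry should suffer.

Step 4
Reactants: 5 propargyl alcohol
Product: 6 4-methoxybenzyl propargyl ether
Conditions: NaH, PMBCl, n-Bu4NI (cat.), THF/DMF, 0 °C to rt
Reagents that add atoms: 4-methoxybenzyl chloride, COc1ccc(CCl)cc1
Why: Williamson etherification of the primary alkoxide; the PMB group is chosen because it survives all later steps and is removed oxidatively in the presence of silyl ethers and acetates.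

Step 5
Reactants: 6 4-methoxybenzyl propargyl ether
Product: 8 methyl 4-(PMB-oxy)but-2-ynoate, via lithium acetylide 7 (not isolated)
Conditions: n-BuLi, THF, −78 °C; then ClCO2Me, −78 to 0 °C
Reagents that add atoms: methyl chloroformate, COC(=O)Cl
Why: deprotonation of the terminal alkyne and C-acylation of the lithium acetylide with a chloroformate is the standard route to 2-ynoates.

Step 6
Reactants: 8 methyl 4-(PMB-oxy)but-2-ynoate; 4 (2E)-4,4-dimethoxy-3-methylbut-2-enal
Product: 10 methyl (2Z)-2-[(2E)-1-hydroxy-4,4-dimethoxy-3-methylbut-2-en-1-yl]-4-(PMB-oxy)but-2-enoate (racemic), via vinylalane 9 (not isolated)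
Conditions: i-Bu2AlH, NMO, THF, 0 °C; then 4, 0 °C
Reagents that add atoms: none
Why: vinylalumination, in which syn conjugate hydroalumination of the ynoate puts aluminium on the α-carbon cis to the new hydrogen and the α-alumino acrylate adds 1,2 to the enal with retention, so the ester ends up cis to CH2OPMB (the geometry that later places the C3 and C6 arms cis on the oxirane) while C1' is formed racemic; the mixture is kept at or below 0 °C so the vinylalane does not isomerise.

Step 7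
Reactants: 10 methyl (2Z)-2-[(2E)-1-hydroxy-4,4-dimethoxy-3-methylbut-2-en-1-yl]-4-(PMB-oxy)but-2-enoate (racemic)
Product: 11 (2E,5E)-3-(hydroxymethyl)-7,7-dimethoxy-6-methyl-1-(PMB-oxy)hepta-2,5-dien-4-ol (racemic)
Conditions: i-Bu2AlH (excess), CH2Cl2, −78 °C
Reagents that add atoms: none
Why: 1,2-reduction of the conjugated ester to the primary allylic alcohol turns the electron-poor acrylate alkene into an electron-rich allylic alcohol alkene that the Ti(Oi-Pr)4/tartrate/t-BuOOH system can epoxidise.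

Step 8
Reactants: 11 (2E,5E)-3-(hydroxymethyl)-7,7-dimethoxy-6-methyl-1-(PMB-oxy)hepta-2,5-dien-4-ol (racemic)
Product: 12 (2E,5E)-3-(TBS-oxymethyl)-7,7-dimethoxy-6-methyl-1-(PMB-oxy)hepta-2,5-dien-4-ol (racemic)
Conditions: TBSCl, imidazole, CH2Cl2, −20 to 0 °C
Reagents that add atoms: tert-butyldimethylsilyl chloride, CC(C)(C)[Si](C)(C)Cl
Why: silyl ether formation is much faster at the unhindered primary hydroxyl than at the secondary carbinol flanked by two trisubstituted alkenes, which leaves the C1' hydroxyl as the only group able to direct the epoxidation.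

Step 9
Reactants: 12 (2E,5E)-3-(TBS-oxymethyl)-7,7-dimethoxy-6-methyl-1-(PMB-oxy)hepta-2,5-dien-4-ol (racemic)
Product: 13 (1R,2E)-1-[(2R,3R)-2-(TBS-oxymethyl)-3-(PMB-oxymethyl)oxiran-2-yl]-4,4-dimethoxy-3-methylbut-2-en-1-ol
Conditions: Ti(Oi-Pr)4 (15 mol %), D-(−)-DIPT (18 mol %), t-BuOOH (0.45 equiv), 4 Å molecular sieves, CH2Cl2, −20 °C
Reagents that add atoms: tert-butyl hydroperoxide, CC(C)(C)OO
Why: Sharpless kinetic resolution, in which the peroxide complex assembled from Ti(Oi-Pr)4, D-(−)-DIPT and t-BuOOH should epoxidise the (R)-carbinol much faster than the (S)-carbinol (left behind) and deliver oxygen to the C4=C5 face that sets both oxirane carbons R with the erythro relation to C1', while C2'=C3' is spared because its methyl group cis to the carbinol clashes in the loaded complex and the acetal makes it electron-poor.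

Step 10
Reactants: 13 (1R,2E)-1-[(2R,3R)-2-(TBS-oxymethyl)-3-(PMB-oxymethyl)oxiran-2-yl]-4,4-dimethoxy-3-methylbut-2-en-1-ol
Product: 14 (1S,2E)-1-[(2R,3R)-2-(TBS-oxymethyl)-3-(PMB-oxymethyl)oxiran-2-yl]-4,4-dimethoxy-3-methylbut-2-en-1-yl acetate
Conditions: PPh3, DIAD, AcOH, toluene, 0 °C to rt
Reagents that add atoms: acetic acid, CC(=O)O
Why: Mitsunobu reaction, in which acetate displaces the alkoxyphosphonium group at the allylic C1' by SN2 with inversion (1R to 1S), turning the erythro epoxy alcohol into the threo epoxy acetate of the target and installing the ester in the same operation, attack at the fully substituted C3' terminus being sterically blocked.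

Step 11
Reactants: 14 (1S,2E)-1-[(2R,3R)-2-(TBS-oxymethyl)-3-(PMB-oxymethyl)oxiran-2-yl]-4,4-dimethoxy-3-methylbut-2-en-1-yl acetate
Product: 15 (1S,2E)-1-[(2R,3R)-2-(hydroxymethyl)-3-(PMB-oxymethyl)oxiran-2-yl]-4,4-dimethoxy-3-methylbut-2-en-1-yl acetate
Conditions: HF·pyridine, pyridine, THF, 0 °C
Reagents that add atoms: none
Why: fluoride cleavage of the primary silyl ether under pyridine-buffered, non-basic conditions should spare the acetal, oxirane and PMB ether and avoid base-induced migration of the neighbouring acetate.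

Step 12
Reactants: 15 (1S,2E)-1-[(2R,3R)-2-(hydroxymethyl)-3-(PMB-oxymethyl)oxiran-2-yl]-4,4-dimethoxy-3-methylbut-2-en-1-yl acetate
Product: 16 (1S,2E)-1-[(2R,3R)-2-formyl-3-(PMB-oxymethyl)oxiran-2-yl]-4,4-dimethoxy-3-methylbut-2-en-1-yl acetate
Conditions: DMP, NaHCO3, CH2Cl2, 0 °C to rt
Reagents that add atoms: none
Why: Dess–Martin oxidation of the primary alcohol is neutral and fast, and the aldehyde formed has no α-hydrogen, so C4 cannot epimerise.

Step 13
Reactants: 16 (1S,2E)-1-[(2R,3R)-2-formyl-3-(PMB-oxymethyl)oxiran-2-yl]-4,4-dimethoxy-3-methylbut-2-en-1-yl acetate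
Product: 17 (1S,2E)-1-[(2R,3R)-2-(1-hydroxyprop-2-en-1-yl)-3-(PMB-oxymethyl)oxiran-2-yl]-4,4-dimethoxy-3-methylbut-2-en-1-yl acetate (both C3 carbinol epimers)
Conditions: CH2=CHBr, CrCl2, NiCl2 (cat.), DMF, rt
Reagents that add atoms: vinyl bromide, C=CBr
Why: Nozaki–Hiyama–Kishi reaction, in which zerovalent nickel inserts into the C–Br bond, the vinyl group passes to trivalent chromium and this weakly basic alkenylchromium adds only to the aldehyde, leaving acetate and oxirane untouched; the new C3 carbinol forms as an epimer mixture that is immaterial because C3 ends as a ketone.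

Step 14
Reactants: 17 (1S,2E)-1-[(2R,3R)-2-(1-hydroxyprop-2-en-1-yl)-3-(PMB-oxymethyl)oxiran-2-yl]-4,4-dimethoxy-3-methylbut-2-en-1-yl acetate (both C3 carbinol epimers)
Product: 18 (1S,2E)-1-[(2R,3R)-2-[1-(TBS-oxy)prop-2-en-1-yl]-3-(PMB-oxymethyl)oxiran-2-yl]-4,4-dimethoxy-3-methylbut-2-en-1-yl acetate (C3 epimers)
Conditions: TBSOTf, 2,6-lutidine, CH2Cl2, −78 °C
Reagents that add atoms: tert-butyldimethylsilyl triflate, CC(C)(C)[Si](C)(C)OS(=O)(=O)C(F)(F)F
Why: silylation with the silyl triflate and a hindered base caps the crowded secondary carbinol at a temperature at which the dimethyl acetal is not activated, and blocks the C3 hydroxyl against acetyl migration and against the coming oxidations.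

Step 15
Reactants: 18 (1S,2E)-1-[(2R,3R)-2-[1-(TBS-oxy)prop-2-en-1-yl]-3-(PMB-oxymethyl)oxiran-2-yl]-4,4-dimethoxy-3-methylbut-2-en-1-yl acetate (C3 epimers)
Product: 19 (1S,2E)-1-[(2R,3R)-3-(hydroxymethyl)-2-[1-(TBS-oxy)prop-2-en-1-yl]oxiran-2-yl]-4,4-dimethoxy-3-methylbut-2-en-1-yl acetate (C3 epimers)
Conditions: DDQ, CH2Cl2/aqueous Na2HPO4–NaH2PO4 buffer (pH 7), 0 °C
Reagents that add atoms: none
Why: oxidative cleavage of the electron-rich PMB ether by DDQ is orthogonal to the silyl ether, the acetates and the buffered acetal.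

Step 16
Reactants: 19 (1S,2E)-1-[(2R,3R)-3-(hydroxymethyl)-2-[1-(TBS-oxy)prop-2-en-1-yl]oxiran-2-yl]-4,4-dimethoxy-3-methylbut-2-en-1-yl acetate (C3 epimers)
Product: 20 (1S,2E)-1-[(2R,3S)-3-formyl-2-[1-(TBS-oxy)prop-2-en-1-yl]oxiran-2-yl]-4,4-dimethoxy-3-methylbut-2-en-1-yl acetate (C3 epimers)
Conditions: DMP, NaHCO3, CH2Cl2, 0 °C to rt
Reagents that add atoms: none
Why: Dess–Martin oxidation under buffered conditions gives the epoxy aldehyde without epimerising C5, whose oxirane hydrogen is poorly acidic (the descriptor at C5 changes only because of priorities).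

Step 17
Reactants: 20 (1S,2E)-1-[(2R,3S)-3-formyl-2-[1-(TBS-oxy)prop-2-en-1-yl]oxiran-2-yl]-4,4-dimethoxy-3-methylbut-2-en-1-yl acetate (C3 epimers); 21 2-bromoprop-2-en-1-ol
Product: 22 (1S,2E)-1-[(2R,3R)-3-[1-hydroxy-2-(hydroxymethyl)prop-2-en-1-yl]-2-[1-(TBS-oxy)prop-2-en-1-yl]oxiran-2-yl]-4,4-dimethoxy-3-methylbut-2-en-1-yl acetate (C3 and C6 epimers)
Conditions: CrCl2 (excess), NiCl2 (cat.), DMF, rt
Reagents that add atoms: none
Why: Nozaki–Hiyama–Kishi reaction again, in which the alkenylchromium reagent from the bromoallyl alcohol is not basic enough to be quenched by its own hydroxyl or to touch the acetate, adds to the C6 aldehyde and builds the 1,1-disubstituted alkene carrying CH2OH; the C6 carbinol epimers are carried on together.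

Step 18
Reactants: 22 (1S,2E)-1-[(2R,3R)-3-[1-hydroxy-2-(hydroxymethyl)prop-2-en-1-yl]-2-[1-(TBS-oxy)prop-2-en-1-yl]oxiran-2-yl]-4,4-dimethoxy-3-methylbut-2-en-1-yl acetate (C3 and C6 epimers)
Product: 23 (1S,2E)-1-[(2R,3R)-3-[2-(acetoxymethyl)-1-hydroxyprop-2-en-1-yl]-2-[1-(TBS-oxy)prop-2-en-1-yl]oxiran-2-yl]-4,4-dimethoxy-3-methylbut-2-en-1-yl acetate (C3 and C6 epimers)
Conditions: AcCl, 2,4,6-collidine, CH2Cl2, −78 °C
Reagents that add atoms: acetyl chloride, CC(=O)Cl
Why: selective acylation, since acetyl chloride with the hindered base collidine at low temperature esterifies the primary allylic hydroxyl far faster than the secondary C6 hydroxyl next to the oxirane.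

Step 19
Reactants: 23 (1S,2E)-1-[(2R,3R)-3-[2-(acetoxymethyl)-1-hydroxyprop-2-en-1-yl]-2-[1-(TBS-oxy)prop-2-en-1-yl]oxiran-2-yl]-4,4-dimethoxy-3-methylbut-2-en-1-yl acetate (C3 and C6 epimers)
Product: 24 (1S,2E)-1-[(2R,3R)-3-[2-(acetoxymethyl)-1-(TBS-oxy)prop-2-en-1-yl]-2-[1-(TBS-oxy)prop-2-en-1-yl]oxiran-2-yl]-4,4-dimethoxy-3-methylbut-2-en-1-yl acetate (C3 and C6 epimers)
Conditions: TBSOTf, 2,6-lutidine, CH2Cl2, −78 to −40 °C
Reagents that add atoms: tert-butyldimethylsilyl triflate, CC(C)(C)[Si](C)(C)OS(=O)(=O)C(F)(F)F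
Why: silylation of the remaining secondary carbinol, kept cold so that the dimethyl acetal is not activated, gives the fully protected epoxy 1,7-diene and removes the last free hydroxyl that could migrate an acetate or promote alkene isomerisation under the metathesis catalyst.

Step 20
Reactants: 24 (1S,2E)-1-[(2R,3R)-3-[2-(acetoxymethyl)-1-(TBS-oxy)prop-2-en-1-yl]-2-[1-(TBS-oxy)prop-2-en-1-yl]oxiran-2-yl]-4,4-dimethoxy-3-methylbut-2-en-1-yl acetate (C3 and C6 epimers)
Product: 25 [(1R,6R)-1-[(1S,2E)-1-acetoxy-4,4-dimethoxy-3-methylbut-2-en-1-yl]-2,5-bis(TBS-oxy)-7-oxabicyclo[4.1.0]hept-3-en-4-yl]methyl acetate (carbinol epimers)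
Conditions: RuCl2(=CHPh)(PCy3)(H2IMes) (second-generation Grubbs catalyst, 10 mol %), toluene, 0.005 M, 80 °C, argon purge
Reagents that add atoms: none
Why: The benzylidene of RuCl2(=CHPh)(PCy3)(H2IMes) exchanges onto the monosubstituted vinyl group at C2, the resulting alkylidene undergoes intramolecular [2+2] cycloaddition with the 1,1-disubstituted alkene at C1, and the metallacyclobutane cycloreverts to release ethylene and the C1=C2 bond. The closest known reaction type is ring-closing olefin metathesis of 1,7-dienes to trisubstituted cyclohexenes, as used for carbasugars and cyclitols. The single carbocycle C1–C6 closes as a six-membered ring by alkene metathesis, the cis-oxirane C4–C5 holding the C3 and C6 arms on one face so that the two alkenes can meet. No stereocentre is created: C4, C5 and C1' are fixed beforehand and all C3/C6 carbinol epimers give the same ring skeleton. The selectivity needed is six-membered closure onto C1=CH2 in preference to five-membered closure onto C2' or cross-metathesis at the chain alkene. It should be secured because C2'=C3' is trisubstituted, flanked by the acetoxy carbon and inductively deactivated by the acetal, and because high dilution with removal of ethylene favours the intramolecular path.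

Step 21
Reactants: 25 [(1R,6R)-1-[(1S,2E)-1-acetoxy-4,4-dimethoxy-3-methylbut-2-en-1-yl]-2,5-bis(TBS-oxy)-7-oxabicyclo[4.1.0]hept-3-en-4-yl]methyl acetate (carbinol epimers)
Product: 26 [(1R,6R)-1-[(1S,2E)-1-acetoxy-3-methyl-4-oxobut-2-en-1-yl]-2,5-bis(TBS-oxy)-7-oxabicyclo[4.1.0]hept-3-en-4-yl]methyl acetate (carbinol epimers)
Conditions: pyridinium p-toluenesulfonate (cat.), acetone/H2O 10:1, rt
Reagents that add atoms: water, O
Why: acid-catalysed acetal hydrolysis, in which the allylic dimethyl acetal ionises easily to a conjugated oxocarbenium ion and is cleaved under conditions too mild for the hindered secondary silyl ethers, the acetates or the oxirane.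

Step 22
Reactants: 26 [(1R,6R)-1-[(1S,2E)-1-acetoxy-3-methyl-4-oxobut-2-en-1-yl]-2,5-bis(TBS-oxy)-7-oxabicyclo[4.1.0]hept-3-en-4-yl]methyl acetate (carbinol epimers)
Product: 27 [(1R,6R)-1-[(1S,2E,4E)-1-acetoxy-3-methyl-6-oxohexa-2,4-dien-1-yl]-2,5-bis(TBS-oxy)-7-oxabicyclo[4.1.0]hept-3-en-4-yl]methyl acetate (carbinol epimers)
Conditions: Ph3P=CHCHO (slight excess), toluene, 80 °C
Reagents that add atoms: (triphenylphosphoranylidene)acetaldehyde, O=CC=P(c1ccccc1)(c1ccccc1)c1ccccc1
Why: Wittig reaction with the stabilised formyl ylide adds C5'–C6' and should give the E alkene C4'=C5', the ylide being neutral enough for the acetates and used in only slight excess so that the product dienal is not homologated again.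

Step 23
Reactants: 27 [(1R,6R)-1-[(1S,2E,4E)-1-acetoxy-3-methyl-6-oxohexa-2,4-dien-1-yl]-2,5-bis(TBS-oxy)-7-oxabicyclo[4.1.0]hept-3-en-4-yl]methyl acetate (carbinol epimers)
Product: 28 [(1R,6R)-1-[(1S,2E,4E)-1-acetoxy-3-methyl-6-oxohexa-2,4-dien-1-yl]-2,5-dihydroxy-7-oxabicyclo[4.1.0]hept-3-en-4-yl]methyl acetate (carbinol epimers)
Conditions: HF·pyridine, pyridine, THF, 0 °C to rt
Reagents that add atoms: none
Why: fluoride-mediated desilylation with pyridine-buffered HF·pyridine removes both secondary silyl ethers while sparing acetates, dienal and oxirane, and the diol is oxidised at once so that acetyl migration has no time to occur.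

Step 24
Reactants: 28 [(1R,6R)-1-[(1S,2E,4E)-1-acetoxy-3-methyl-6-oxohexa-2,4-dien-1-yl]-2,5-dihydroxy-7-oxabicyclo[4.1.0]hept-3-en-4-yl]methyl acetate (carbinol epimers)
Product: 29 [(1R,6S)-1-[(1S,2E,4E)-1-acetoxy-3-methyl-6-oxohexa-2,4-dien-1-yl]-2,5-dioxo-7-oxabicyclo[4.1.0]hept-3-en-4-yl]methyl acetate
Conditions: DMP (excess), NaHCO3, CH2Cl2, 0 °C to rt
Reagents that add atoms: none
Why: Dess–Martin oxidation of both allylic carbinols under buffered, non-basic conditions converges all C3/C6 epimers on the ene-dione without touching C1', C4 or C5 (the descriptor at C5 changes only because of priorities).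

**Compound list**

1 | 1,1-dimethoxyacetone | CC(=O)C(OC)OC | starting material
2 | ethyl (2E)-4,4-dimethoxy-3-methylbut-2-enoate | CCOC(=O)/C=C(C)/C(OC)OC | intermediate
3 | (2E)-4,4-dimethoxy-3-methylbut-2-en-1-ol | OC/C=C(C)/C(OC)OC | intermediate
4 | (2E)-4,4-dimethoxy-3-methylbut-2-enal | O=C/C=C(C)/C(OC)OC | intermediate
5 | propargyl alcohol | C#CCO | starting material
6 | 4-methoxybenzyl propargyl ether | C#CCOCc1ccc(OC)cc1 | intermediate
7 | lithium acetylide of 6 (not isolated) | [Li]C#CCOCc1ccc(OC)cc1 | intermediate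
8 | methyl 4-(PMB-oxy)but-2-ynoate | COC(=O)C#CCOCc1ccc(OC)cc1 | intermediate
9 | vinylalane, methyl 2-(diisobutylalumanyl)-4-(PMB-oxy)but-2-enoate with Al cis to H and the ester cis to CH2OPMB (not isolated) | COC(=O)/C(=C\COCc1ccc(OC)cc1)[Al](CC(C)C)CC(C)C | intermediate
10 | methyl (2Z)-2-[(2E)-1-hydroxy-4,4-dimethoxy-3-methylbut-2-en-1-yl]-4-(PMB-oxy)but-2-enoate (racemic) | COC(=O)/C(=C\COCc1ccc(OC)cc1)C(O)/C=C(C)/C(OC)OC | intermediate
11 | (2E,5E)-3-(hydroxymethyl)-7,7-dimethoxy-6-methyl-1-(PMB-oxy)hepta-2,5-dien-4-ol (racemic) | OC/C(=C\COCc1ccc(OC)cc1)C(O)/C=C(C)/C(OC)OC | intermediate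
12 | (2E,5E)-3-(TBS-oxymethyl)-7,7-dimethoxy-6-methyl-1-(PMB-oxy)hepta-2,5-dien-4-ol (racemic) | CC(C)(C)[Si](C)(C)OC/C(=C\COCc1ccc(OC)cc1)C(O)/C=C(C)/C(OC)OC | intermediate
13 | (1R,2E)-1-[(2R,3R)-2-(TBS-oxymethyl)-3-(PMB-oxymethyl)oxiran-2-yl]-4,4-dimethoxy-3-methylbut-2-en-1-ol | CC(C)(C)[Si](C)(C)OC[C@]1([C@@H](/C=C(C)/C(OC)OC)O)O[C@@H]1COCc1ccc(OC)cc1 | intermediate
14 | (1S,2E)-1-[(2R,3R)-2-(TBS-oxymethyl)-3-(PMB-oxymethyl)oxiran-2-yl]-4,4-dimethoxy-3-methylbut-2-en-1-yl acetate | CC(C)(C)[Si](C)(C)OC[C@]1([C@H](/C=C(C)/C(OC)OC)OC(C)=O)O[C@@H]1COCc1ccc(OC)cc1 | intermediate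
15 | (1S,2E)-1-[(2R,3R)-2-(hydroxymethyl)-3-(PMB-oxymethyl)oxiran-2-yl]-4,4-dimethoxy-3-methylbut-2-en-1-yl acetate | OC[C@]1([C@H](/C=C(C)/C(OC)OC)OC(C)=O)O[C@@H]1COCc1ccc(OC)cc1 | intermediate
16 | (1S,2E)-1-[(2R,3R)-2-formyl-3-(PMB-oxymethyl)oxiran-2-yl]-4,4-dimethoxy-3-methylbut-2-en-1-yl acetate | O=C[C@]1([C@H](/C=C(C)/C(OC)OC)OC(C)=O)O[C@@H]1COCc1ccc(OC)cc1 | intermediate
17 | (1S,2E)-1-[(2R,3R)-2-(1-hydroxyprop-2-en-1-yl)-3-(PMB-oxymethyl)oxiran-2-yl]-4,4-dimethoxy-3-methylbut-2-en-1-yl acetate (C3 epimers) | C=CC(O)[C@]1([C@H](/C=C(C)/C(OC)OC)OC(C)=O)O[C@@H]1COCc1ccc(OC)cc1 | intermediate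
18 | (1S,2E)-1-[(2R,3R)-2-[1-(TBS-oxy)prop-2-en-1-yl]-3-(PMB-oxymethyl)oxiran-2-yl]-4,4-dimethoxy-3-methylbut-2-en-1-yl acetate (C3 epimers) | C=CC(O[Si](C)(C)C(C)(C)C)[C@]1([C@H](/C=C(C)/C(OC)OC)OC(C)=O)O[C@@H]1COCc1ccc(OC)cc1 | intermediate
19 | (1S,2E)-1-[(2R,3R)-3-(hydroxymethyl)-2-[1-(TBS-oxy)prop-2-en-1-yl]oxiran-2-yl]-4,4-dimethoxy-3-methylbut-2-en-1-yl acetate (C3 epimers) | C=CC(O[Si](C)(C)C(C)(C)C)[C@]1([C@H](/C=C(C)/C(OC)OC)OC(C)=O)O[C@@H]1CO | intermediate
20 | (1S,2E)-1-[(2R,3S)-3-formyl-2-[1-(TBS-oxy)prop-2-en-1-yl]oxiran-2-yl]-4,4-dimethoxy-3-methylbut-2-en-1-yl acetate (C3 epimers) | C=CC(O[Si](C)(C)C(C)(C)C)[C@]1([C@H](/C=C(C)/C(OC)OC)OC(C)=O)O[C@@H]1C=O | intermediate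
21 | 2-bromoprop-2-en-1-ol | OCC(Br)=C | starting material
22 | (1S,2E)-1-[(2R,3R)-3-[1-hydroxy-2-(hydroxymethyl)prop-2-en-1-yl]-2-[1-(TBS-oxy)prop-2-en-1-yl]oxiran-2-yl]-4,4-dimethoxy-3-methylbut-2-en-1-yl acetate (C3 and C6 epimers) | C=CC(O[Si](C)(C)C(C)(C)C)[C@]1([C@H](/C=C(C)/C(OC)OC)OC(C)=O)O[C@@H]1C(O)C(=C)CO | intermediate
23 | (1S,2E)-1-[(2R,3R)-3-[2-(acetoxymethyl)-1-hydroxyprop-2-en-1-yl]-2-[1-(TBS-oxy)prop-2-en-1-yl]oxiran-2-yl]-4,4-dimethoxy-3-methylbut-2-en-1-yl acetate (C3 and C6 epimers) | C=CC(O[Si](C)(C)C(C)(C)C)[C@]1([C@H](/C=C(C)/C(OC)OC)OC(C)=O)O[C@@H]1C(O)C(=C)COC(C)=O | intermediate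
24 | (1S,2E)-1-[(2R,3R)-3-[2-(acetoxymethyl)-1-(TBS-oxy)prop-2-en-1-yl]-2-[1-(TBS-oxy)prop-2-en-1-yl]oxiran-2-yl]-4,4-dimethoxy-3-methylbut-2-en-1-yl acetate (C3 and C6 epimers) | C=CC(O[Si](C)(C)C(C)(C)C)[C@]1([C@H](/C=C(C)/C(OC)OC)OC(C)=O)O[C@@H]1C(O[Si](C)(C)C(C)(C)C)C(=C)COC(C)=O | intermediate
25 | [(1R,6R)-1-[(1S,2E)-1-acetoxy-4,4-dimethoxy-3-methylbut-2-en-1-yl]-2,5-bis(TBS-oxy)-7-oxabicyclo[4.1.0]hept-3-en-4-yl]methyl acetate (carbinol epimers) | CC(=O)OCC1=CC(O[Si](C)(C)C(C)(C)C)[C@]2([C@H](/C=C(C)/C(OC)OC)OC(C)=O)O[C@@H]2C1O[Si](C)(C)C(C)(C)C | intermediate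
26 | [(1R,6R)-1-[(1S,2E)-1-acetoxy-3-methyl-4-oxobut-2-en-1-yl]-2,5-bis(TBS-oxy)-7-oxabicyclo[4.1.0]hept-3-en-4-yl]methyl acetate (carbinol epimers) | CC(=O)OCC1=CC(O[Si](C)(C)C(C)(C)C)[C@]2([C@H](/C=C(C)/C=O)OC(C)=O)O[C@@H]2C1O[Si](C)(C)C(C)(C)C | intermediate
27 | [(1R,6R)-1-[(1S,2E,4E)-1-acetoxy-3-methyl-6-oxohexa-2,4-dien-1-yl]-2,5-bis(TBS-oxy)-7-oxabicyclo[4.1.0]hept-3-en-4-yl]methyl acetate (carbinol epimers) | CC(=O)OCC1=CC(O[Si](C)(C)C(C)(C)C)[C@]2([C@H](/C=C(C)/C=C/C=O)OC(C)=O)O[C@@H]2C1O[Si](C)(C)C(C)(C)C | intermediate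
28 | [(1R,6R)-1-[(1S,2E,4E)-1-acetoxy-3-methyl-6-oxohexa-2,4-dien-1-yl]-2,5-dihydroxy-7-oxabicyclo[4.1.0]hept-3-en-4-yl]methyl acetate (carbinol epimers) | CC(=O)OCC1=CC(O)[C@]2([C@H](/C=C(C)/C=C/C=O)OC(C)=O)O[C@@H]2C1O | intermediate
29 | [(1R,6S)-1-[(1S,2E,4E)-1-acetoxy-3-methyl-6-oxohexa-2,4-dien-1-yl]-2,5-dioxo-7-oxabicyclo[4.1.0]hept-3-en-4-yl]methyl acetate | CC(=O)OCC1=CC(=O)[C@]2([C@H](/C=C(C)/C=C/C=O)OC(C)=O)O[C@@H]2C1=O | target

**Count and risks**

Total step count: 24. Longest linear sequence: 22 steps (steps 1 to 3, then steps 6 to 24, from 1,1-dimethoxyacetone). The two-step branch from propargyl alcohol (steps 4 and 5) joins in step 6, and 2-bromoprop-2-en-1-ol enters in step 17.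

Steps most likely to fail:

Step 10 (inversion at C1'). The displacement may be slow at a carbinol flanked by the fully substituted oxirane carbon, so that elimination, allylic transposition or incomplete inversion erodes the material. The fallback avoids the inversion and lets the primary hydroxyl direct the epoxidation. It sets out from racemic 12 (the (S)-enantiomer recovered from step 9 can be fed in as well). Acetylation with Ac2O, DMAP and pyridine should give the racemic dienyl acetate F1, and HF·pyridine in pyridine/THF should free the primary allylic alcohol, hydroxy acetate F2. A Sharpless asymmetric epoxidation of F2 with Ti(Oi-Pr)4, L-(+)-DIPT and t-BuOOH at −20 °C should then deliver oxygen to the same face of C4=C5 in both enantiomers under reagent control. The (S)-configured half gives 15 directly; the (R)-configured half gives its C1' epimer, epoxy acetate F3, which is removed by chromatography. The route is rejoined at 15, and this detour also bypasses step 9.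

Step 20 (ring closure). Loading and closure may be slow because both alkenes sit next to bulky silyl ethers and the quaternary oxirane carbon, so that oligomerisation or catalyst decay competes. The fallback closes the ring one stage earlier on a less crowded substrate. It sets out from 23, whose C6 hydroxyl is still free; metathesis with RuCl2(=CHPh)(PCy3)(H2IMes) in toluene, with 1,4-benzoquinone added to suppress alkene isomerisation, should give the cyclohexenol F4, a free allylic hydroxyl next to the disubstituted alkene being known to speed such closures. Silylation with TBSOTf and 2,6-lutidine then returns to 25.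

Step 17 (alkenylchromium addition with a free hydroxyl). The organochromium reagent may be protonated by the hydroxyl of 21, or the α-branched bromide may couple sluggishly, leaving aldehyde 20 to decompose. The fallback sets out from 20 and 21 and uses a protected reagent. Compound 21 is silylated with TBSCl and imidazole to the bromoallyl silyl ether F5, and the CrCl2/NiCl2 coupling of F5 with 20 should give the carbinol F6. TBSOTf with 2,6-lutidine gives the tris(silyl ether) F7, HF·pyridine in pyridine/THF at 0 °C removes only the primary silyl group to give the allylic alcohol F8, and Ac2O with pyridine and DMAP returns to 24.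

**Further compounds**

F1 | step 10 | (2E,5E)-3-(TBS-oxymethyl)-7,7-dimethoxy-6-methyl-1-(PMB-oxy)hepta-2,5-dien-4-yl acetate (racemic) | CC(C)(C)[Si](C)(C)OC/C(=C\COCc1ccc(OC)cc1)C(OC(C)=O)/C=C(C)/C(OC)OC
F2 | step 10 | (2E,5E)-3-(hydroxymethyl)-7,7-dimethoxy-6-methyl-1-(PMB-oxy)hepta-2,5-dien-4-yl acetate (racemic) | OC/C(=C\COCc1ccc(OC)cc1)C(OC(C)=O)/C=C(C)/C(OC)OC
F3 | step 10 | (1R,2E)-1-[(2R,3R)-2-(hydroxymethyl)-3-(PMB-oxymethyl)oxiran-2-yl]-4,4-dimethoxy-3-methylbut-2-en-1-yl acetate | OC[C@]1([C@@H](/C=C(C)/C(OC)OC)OC(C)=O)O[C@@H]1COCc1ccc(OC)cc1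
F4 | step 20 | [(1R,6R)-1-[(1S,2E)-1-acetoxy-4,4-dimethoxy-3-methylbut-2-en-1-yl]-5-hydroxy-2-(TBS-oxy)-7-oxabicyclo[4.1.0]hept-3-en-4-yl]methyl acetate (carbinol epimers) | CC(=O)OCC1=CC(O[Si](C)(C)C(C)(C)C)[C@]2([C@H](/C=C(C)/C(OC)OC)OC(C)=O)O[C@@H]2C1O
F5 | step 17 | [(2-bromoprop-2-en-1-yl)oxy](tert-butyl)dimethylsilane | C=C(Br)CO[Si](C)(C)C(C)(C)C
F6 | step 17 | (1S,2E)-1-[(2R,3R)-3-[1-hydroxy-2-(TBS-oxymethyl)prop-2-en-1-yl]-2-[1-(TBS-oxy)prop-2-en-1-yl]oxiran-2-yl]-4,4-dimethoxy-3-methylbut-2-en-1-yl acetate (carbinol epimers) | C=CC(O[Si](C)(C)C(C)(C)C)[C@]1([C@H](/C=C(C)/C(OC)OC)OC(C)=O)O[C@@H]1C(O)C(=C)CO[Si](C)(C)C(C)(C)C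
F7 | step 17 | (1S,2E)-1-[(2R,3R)-3-[1-(TBS-oxy)-2-(TBS-oxymethyl)prop-2-en-1-yl]-2-[1-(TBS-oxy)prop-2-en-1-yl]oxiran-2-yl]-4,4-dimethoxy-3-methylbut-2-en-1-yl acetate (carbinol epimers) | C=CC(O[Si](C)(C)C(C)(C)C)[C@]1([C@H](/C=C(C)/C(OC)OC)OC(C)=O)O[C@@H]1C(O[Si](C)(C)C(C)(C)C)C(=C)CO[Si](C)(C)C(C)(C)C
F8 | step 17 | (1S,2E)-1-[(2R,3R)-3-[2-(hydroxymethyl)-1-(TBS-oxy)prop-2-en-1-yl]-2-[1-(TBS-oxy)prop-2-en-1-yl]oxiran-2-yl]-4,4-dimethoxy-3-methylbut-2-en-1-yl acetate (carbinol epimers) | C=CC(O[Si](C)(C)C(C)(C)C)[C@]1([C@H](/C=C(C)/C(OC)OC)OC(C)=O)O[C@@H]1C(O[Si](C)(C)C(C)(C)C)C(=C)CO
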